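The earlier runs and the new flask are calculated for an exercise.

Green had 27.2% of its Q left at 7.3 h, while grey, charged with half as much Q and the same E, had 20.3%, less than green by 6.9 percentage points, and a single reading scatters by 0.333% of the green charge. The bench rule of a pseudo-first-order decay gives the same share left at any charge, for the same E over the same hours, so it already fails between these two flasks.

| setting | green | grey | teal | ochre | blue |
|---|---|---|---|---|---|
| Q | 0.120 M | 0.0600 M | 0.120 M | 0.120 M | 0.0240 M |
| E | 0.00600 M | 0.00600 M | 0.00600 M | 0.00900 M | 0.00600 M |
| G |  |  | 0.0600 M |  |  |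
| time |  |  |  |  | 7.3 h |

| run | time / h | [Q] / M |
|---|---|---|
| green run | 1.2 | 0.0957 |
| green run | 2.4 | 0.0768 |
| green run | 3.6 | 0.0622 |
| green run | 4.9 | 0.0495 |
| green run | 6.1 | 0.0406 |
| green run | 7.3 | 0.0327 |
| grey run | 1.2 | 0.0459 |
| grey run | 2.4 | 0.0357 |
| grey run | 3.6 | 0.0264 |
| grey run | 4.9 | 0.0199 |
| grey run | 6.1 | 0.0153 |
| grey run | 7.3 | 0.0122 |
| teal run | 1.2 | 0.0965 |
| teal run | 2.4 | 0.0769 |
| teal run | 3.6 | 0.0621 |
| teal run | 4.9 | 0.0498 |
| teal run | 6.1 | 0.0410 |
| teal run | 7.3 | 0.0331 |
| ochre run | 1.2 | 0.0861 |
| ochre run | 2.4 | 0.0605 |
| ochre run | 3.6 | 0.0434 |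
| ochre run | 4.9 | 0.0294 |
| ochre run | 6.1 | 0.0214 |
| ochre run | 7.3 | 0.0150 |

(scatter of a reading: 4 × 10⁻⁴ M)

- Overall: Q -> G, with E as catalyst.
- Constant volume, constant temperature.
- What is held in complexes is read along with the free species.
- An order is taken over about fifteen percent of the charge, up and down.

- the exponent of [Q] in the starting rate at the charge of the green run (at the point where two percent of the Q have become G) (one fixed amount of G, the same in the runs compared)
- the exponent of [E] in the starting rate at the charge of the green run (at the point where two percent of the Q have become G)
- Q in the blue run at 7.3 h, as a share of the Q charged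

Write the balance of E, charged at 5.00% of the Q in green. Supposing that part of E is held by Q, with free and held E making up the charge, I take the rate as proportional to f over (one plus c f), where f is the fraction of Q left and c is the charge divided by a constant K. Turning a small fraction then costs a little dose, and the costs add up to n = −ln f + c x, where x is the fraction turned. The quantity n is the catalyst dose, the work E has delivered by a given hour, on the scale of K. I assume that whatever E loses on the way, flasks with the same E and the same hours receive the same n. Green, grey and blue each carry 0.00600 M of E, so setting n equal in green and grey at 7.3 h gives a reading of 0.135 M for K and 1.95 for the dose.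

The ratio c marks the border of the bench rule: it is 0.889 in green but 0.178 in blue. At the green charge my rate gives an exponent of [Q] of one over (one plus c), which is 0.529, and I take the exponent of [E] as one. For blue, a first pass with x set to one leaves 17.0% of the charge, and one repeat with x from that pass leaves 16.5%, which is my reckoning. There c x is 0.148 of the dose of 1.95, less than half of it.

The forecast gives 0.53 and 0.96 for the exponents of [Q] and [E] and 16.5% for blue, and it reads the runs this way: “Yet k does not rise as Q falls within a run, so the catalyst must be dying.”

The flask gives 0.50, 1.0 and 16.3%, on these steps: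

    E + Q ⇌ EQ, settled at all times (1.110 M⁻¹)
    EQ → G + E (40.32 h⁻¹)
    E + Q → Vo + Q (1.044 M⁻¹ h⁻¹)
    EQ + Q ⇌ EQ2, settled at all times (20.20 M⁻¹)

A power law fitted to the runs leaves a root mean square residual of 4.2 in units of the scatter and puts blue at 18.5%. Blue's 16.3% corresponds to a dose of 1.97, beside the 1.95 carried from green. Turning a quarter of the charge costs green and ochre, which have the same c, a dose of 0.510. Ochre delivers it in 1.03 h and green in 1.57 h, a ratio of 1.52 for a ratio of E of 1.50.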